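# Proposed synthesis of CNP0250763.1 by an enantioselective Diels–Alder construction of ring C

Locants used throughout: ring C is C1(=O), C2 (bears the coumarin), C3–H, C4(=O), C5 (OH, prenyl), C6H2. Coumarin positions are primed (C2', C3', C4'). The prenyl chain is C1''–C3''.

## The problem

Target 17 is a 7-methoxycoumarin joined through C3' to C2 of a cyclohex-2-ene-1,4-dione (ring C). The only stereocentre is C5, a quaternary carbinol carbon that also carries the prenyl chain. With no second centre to relay from, its (R) configuration has to come from a reagent or a catalyst. The C5 hydroxyl is α to the C4 carbonyl and β to the C1 carbonyl. Acid or base can therefore expel water across C5–C6 and aromatise ring C to the 2-aryl-5-prenylbenzoquinone. The ene-dione is also a strong Michael acceptor, the prenyl alkene is open to radicals, peroxides and acid, and the coumarin lactone does not tolerate hydride or hard carbanions. The free hydroxy ene-dione must therefore appear late and under near-neutral conditions, and the order in which the ring oxygens and the prenyl alkene are introduced matters as much as any bond construction. A short solution is possible because ring C is a cyclohexene whose C2=C3 bond lies 1,4 to C5. Cutting C4–C5 and C6–C1 gives a 2-substituted butadiene with two unsubstituted termini and a 1,1-disubstituted dienophile that carries the C5 oxygen and a one-carbon handle for the prenyl chain. The cycloaddition then creates C5 alone, and C1 and C4 arrive as methylenes that are both allylic to C2=C3 and can be oxidised afterwards.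

## Retrosynthesis

**17 to 16 (cut C2''=C3'').** The prenyl alkene is removed first and traced to a terminal allyl group in 16 by cross-metathesis with 2-methyl-2-butene. Carrying the prenyl group through from the epoxide opening would save one step. It would, however, expose eight allylic hydrogens of a trisubstituted alkene to the ring oxidation, whereas a monosubstituted alkene next to a quaternary carbon is a much poorer substrate for hydrogen abstraction. Metathesis runs under neutral conditions, which the dehydration-prone carbinol requires. The forward reaction must engage only the terminal alkene and leave the conjugated trisubstituted C2=C3 and C3'=C4' bonds alone.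

**16 to 14 (remove the C1 and C4 oxygens).** Both carbonyls are traced to methylenes in 14 through a double allylic oxidation that passes through enone 15. No stereocentre is created, and C5, being quaternary, cannot be epimerised or over-oxidised. Placing the oxygens on the diene instead would alter the key step and add stereocentres. Oxidising before the side chain is built would force both ketones to be masked during the carbanion step. The forward step needs selectivity for the ring methylenes over the side-chain CH2.

**14 to 13 (cut C1''–C2'').** The allyl group is split into a vinyl nucleophile and the methylene of spiro-epoxide 13, so the formyl carbon of the cycloadduct becomes C1''. Homologation of the aldehyde by olefination would pass through a β-acyloxy aldehyde that eliminates readily. Epoxide opening leaves the C5–O bond, and therefore the configuration, untouched. The forward step asks for attack at the unhindered CH2 terminus and tolerance of the coumarin.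

**13 to 11 to 9 (C–O closure and functional-group changes).** The epoxide comes from diol 11 by sulfonylation of the primary hydroxyl and closure by the tertiary alkoxide. Diol 11 comes from cycloadduct 9 by reduction of the aldehyde and removal of the benzoate through 10. No C–C bond is involved, and C5 is carried through unchanged.

**9 to 5 + 8 (cut C4–C5 and C6–C1).** This is the key disconnection: a [4+2] cycloaddition of diene 5 with α-(benzoyloxy)acrolein 8. It removes the ring, the stereocentre and the C5 oxygen in one operation and leaves two achiral fragments of three and two steps. Cuts at C1–C2 or through the coumarin defer the stereocentre to a separate sequence. The forward reaction needs 1,4 ("para") regiochemistry and control of the dienophile face by a chiral catalyst.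

**5 to 4 to 3 to 1 + 2.** The diene is cut between its C2 and the vinyl group to give enol triflate 4 and a vinyl-metal partner. Triflate 4 comes from 3-acetylcoumarin 3, which is the Knoevenagel product of salicylaldehyde 1 and ethyl acetoacetate 2. The acetyl group is thus a masked 1-substituted vinyl cation, and the coumarin is made in one step from commercial materials.

**8 to 7 to 6.** The dienophile is traced to 4H-1,3-dioxin 7 by a retro-hetero-Diels–Alder loss of acetone, and 7 to the commercial dioxanone 6 by enol benzoylation. This delivers the sensitive acyloxyacrolein under neutral thermal conditions, just before use.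

## Roads not taken

**Alternative 1:** ring C is cut at C1–C2. In the forward direction the seco compound A2, a C1 phenyl thioester carrying a (Z)-vinylstannane at C2, is cyclised. The reagents are Pd2(dba)3 (zerovalent palladium) and copper thiophene-2-carboxylate, CuTC (monovalent copper), and the product is the C5 triethylsilyl ether A1. A single mild desilylation then gives 17.
- Merits: the ene-dione is formed at its final oxidation level under neutral conditions, with the prenyl group and C5 already in place. No late C–H oxidation and no metathesis are needed. In this respect it is better than the chosen plan.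
- Weak points: A2 contains a β-stannyl enone that is prone to protodestannylation and Z/E drift, and a β-silyloxy thioester that can eliminate. The configuration at C5 has to be made in a separate asymmetric sequence on an open chain, so the key step does not address the stereochemical problem.
- Comparison: the chosen plan sets C5 and closes the ring in one catalytic step from fragments of three and two steps, and its intermediates up to 14 are robust. It pays with two late oxidation-state adjustments.

**Alternative 2:** the C1–C6 bond and the C5–O bond are formed by a 1,3-dipolar cycloaddition. The nitrile oxide released from hydroximoyl chloride A4 adds to the zinc alkoxide of 2-prenylallyl alcohol A5 under Et2Zn (divalent zinc) and diisopropyl tartrate. The product is the (5R)-isoxazoline A3, in which C5 is set.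
- Merits: the prenyl group, the tertiary oxygen and the C1 carbonyl (as C=N) are all delivered in one event. The controller is cheap, and no organometallic reagent ever meets the coumarin. For installing the prenyl group this is clearly more economical than the three steps of the chosen plan.
- Weak points: the key step does not close ring C. A3 lacks C3, so a one-carbon unit must still be inserted between C2 and the hydroxymethyl carbon (future C4) before a six-membered ring can form. The N–O bond must be cleaved reductively without touching the prenyl alkene or the coumarin. The nitrile oxide bears an activated α-methylene and may dimerise.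
- Comparison: the chosen plan has all six ring carbons in place after its key step.

**Alternative 3:** ring B of the coumarin is formed last. The ring-C acetic acid A7 is esterified with aldehyde 1 by a carbodiimide to give aryl ester A8. Amine-mediated condensation of the ester α-carbon with the formyl group then forms O1'–C2' and C3'=C4' and gives ketal A6, which is hydrolysed to 17.
- Merits: the route is convergent and the coumarin never has to survive a cuprate or a hydride. That is a real advantage over the chosen plan, which must manage exactly that risk in step 9.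
- Weak points: A7 already contains the whole stereochemical problem, so the key step only defers it. The amine condensation and the final acidic ketal hydrolysis both act on a β-hydroxy carbonyl system that can lose water towards the quinone.
- Comparison: the chosen plan instead makes the coumarin first, in one step, and uses it as the aryl group that steers the regiochemistry of the cycloaddition.

Key step: step 6

Assumption: the (R)-diamine salt is taken to shield the dienophile face that leads to (R)-9; the sense of induction is not established for this diene, and the (S)-diamine would be used without other change if the antipode were formed.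

## Route

Step 1
Reactants: 1 2-hydroxy-4-methoxybenzaldehyde; 2 ethyl acetoacetate
Product: 3 3-acetyl-7-methoxy-2H-chromen-2-one
Conditions: piperidine (cat.), EtOH, reflux
Reagents that add atoms: none
Why: Knoevenagel condensation of the β-keto ester with the aldehyde, followed by lactonisation of the phenol onto the ethyl ester; this is the standard entry to 3-acetylcoumarins.

Step 2
Reactants: 3 3-acetyl-7-methoxy-2H-chromen-2-one
Product: 4 1-(7-methoxy-2-oxo-2H-chromen-3-yl)ethenyl trifluoromethanesulfonate
Conditions: Tf2O, 2,6-di-tert-butyl-4-methylpyridine, CH2Cl2, 0 °C to rt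
Reagents that add atoms: trifluoromethanesulfonic anhydride, O=S(=O)(OS(=O)(=O)C(F)(F)F)C(F)(F)F
Why: Enol triflate formation by O-triflylation of the ketone and loss of a methyl proton to the hindered base; the methyl group is the only enolisable position, and no nucleophilic base is present that could add to C4' of the activated coumarin.

Step 3
Reactants: 4 1-(7-methoxy-2-oxo-2H-chromen-3-yl)ethenyl trifluoromethanesulfonate
Product: 5 3-(buta-1,3-dien-2-yl)-7-methoxy-2H-chromen-2-one
Conditions: CH2=CHSnBu3, Pd(PPh3)4 (5 mol %), LiCl, THF, 60 °C
Reagents that add atoms: tributyl(vinyl)stannane, C=C[Sn](CCCC)(CCCC)CCCC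
Why: Stille coupling of an alkenyl triflate with a vinylstannane, the classical route to 2-substituted 1,3-dienes; the electron-poor triflate should add readily to zerovalent palladium, and the diene is kept cold and used promptly.

Step 4
Reactants: 6 2,2-dimethyl-1,3-dioxan-5-one
Product: 7 2,2-dimethyl-4H-1,3-dioxin-5-yl benzoate
Conditions: KN(SiMe3)2, THF, −78 °C; then BzCl
Reagents that add atoms: benzoyl chloride, O=C(Cl)c1ccccc1
Why: O-acylation of a potassium enolate with an aroyl chloride gives the enol ester; the symmetrical ketone has only one kind of α-position.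

Step 5
Reactants: 7 2,2-dimethyl-4H-1,3-dioxin-5-yl benzoate
Product: 8 3-oxoprop-1-en-2-yl benzoate (α-(benzoyloxy)acrolein)
Conditions: toluene, 110 °C, acetone distilled off
Reagents that add atoms: none
Why: Retro-hetero-Diels–Alder fragmentation of the 4H-1,3-dioxin releases acetone and the 2-acyloxyacrolein under neutral conditions; the aldehyde is used directly.

Step 6
Reactants: 5 3-(buta-1,3-dien-2-yl)-7-methoxy-2H-chromen-2-one; 8 3-oxoprop-1-en-2-yl benzoate
Product: 9 (1R)-1-formyl-4-(7-methoxy-2-oxo-2H-chromen-3-yl)cyclohex-3-en-1-yl benzoate
Conditions: (R)-1,1'-binaphthyl-2,2'-diamine (10 mol %), Tf2NH (19 mol %), EtCN, −40 to 0 °C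
Reagents that add atoms: none
Why: Organocatalytic enantioselective Diels–Alder reaction: one ammonium group of the diamine salt condenses reversibly with the formyl group of 8 to an aldiminium ion of lowered LUMO, to which diene 5 adds in a concerted but asynchronous [4+2] event in which the C6–C1 bond (dienophile β-carbon to the diene methylene next to the aryl-bearing C2) runs ahead of C4–C5, and hydrolysis of the product iminium ion releases 9 and the catalyst. The closest known reaction type is the chiral primary ammonium salt-catalysed cycloaddition of α-acyloxyacroleins with acyclic 2-substituted dienes such as isoprene, which gives the 1,4-adducts. Ring C closes by an intermolecular [4π+2π] cycloaddition that forms both σ-bonds suprafacially on each partner. C5 is the only new stereocentre and is under catalyst control: the second N–H of the diammonium salt is expected to hydrogen-bond to the benzoate carbonyl and fix the iminium geometry, so that the binaphthyl wall covers one enantioface of the dienophile. The step needs regioselectivity, which follows from the larger HOMO coefficient at the diene terminus adjacent to the substituted carbon matching the β-carbon of the iminium ion, and site selectivity for the open-chain diene over the cross-conjugated pair made up of C3'=C4' and the methylene, which would give up lactone conjugation and has a substituted terminus. Endo/exo selectivity does not arise because both diene termini are unsubstituted.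

Step 7
Reactants: 9 (1R)-1-formyl-4-(7-methoxy-2-oxo-2H-chromen-3-yl)cyclohex-3-en-1-yl benzoate
Product: 11 3-[(4R)-4-hydroxy-4-(hydroxymethyl)cyclohex-1-en-1-yl]-7-methoxy-2H-chromen-2-one, via hydroxymethyl benzoate 10 (not isolated)
Conditions: NaBH4, MeOH–THF, 0 °C; then K2CO3 (cat.), MeOH, rt; aq. NH4Cl
Reagents that add atoms: none
Why: Borohydride reduction of the aldehyde followed by base-catalysed methanolysis of the benzoate, which is eased by 1,2-acyl shift to the new primary alkoxide. The coumarin is not reduced at 0 °C, any lactone opened by methoxide recloses on neutralisation, and C5 is not involved.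

Step 8
Reactants: 11 3-[(4R)-4-hydroxy-4-(hydroxymethyl)cyclohex-1-en-1-yl]-7-methoxy-2H-chromen-2-one
Product: 13 7-methoxy-3-[(3R)-1-oxaspiro[2.5]oct-5-en-6-yl]-2H-chromen-2-one, via primary tosylate 12 (not isolated)
Conditions: NaH, 1-(p-toluenesulfonyl)imidazole, THF, 0 °C to rt
Reagents that add atoms: none
Why: One-pot epoxide formation from a 1,2-diol: the primary alkoxide is sulfonylated selectively and the tertiary alkoxide closes by intramolecular Williamson displacement at CH2, so the C5–O bond and the configuration are retained.

Step 9
Reactants: 13 7-methoxy-3-[(3R)-1-oxaspiro[2.5]oct-5-en-6-yl]-2H-chromen-2-one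
Product: 14 3-[(4S)-4-hydroxy-4-(prop-2-en-1-yl)cyclohex-1-en-1-yl]-7-methoxy-2H-chromen-2-one
Conditions: CH2=CHMgBr (slow addition), CuBr·SMe2 (10 mol %), THF, −40 to −20 °C; aq. NH4Cl
Reagents that add atoms: vinylmagnesium bromide, C=C[Mg]Br
Why: Copper-catalysed SN2 opening of a 2,2-disubstituted epoxide at its unhindered methylene terminus by a vinyl Grignard reagent; C5 is untouched (the descriptor changes to S only through the priority rules). The α-substituted, donor-bearing coumarin is a poor acceptor at low temperature.

Step 10
Reactants: 14 3-[(4S)-4-hydroxy-4-(prop-2-en-1-yl)cyclohex-1-en-1-yl]-7-methoxy-2H-chromen-2-one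
Product: 16 3-[(4R)-4-hydroxy-3,6-dioxo-4-(prop-2-en-1-yl)cyclohex-1-en-1-yl]-7-methoxy-2H-chromen-2-one, via enone 15 (not isolated)
Conditions: Rh2(cap)4 [dirhodium tetrakis(caprolactamate)] (1 mol %), aq. t-BuOOH (excess), ClCH2CH2Cl, 40 °C, no base
Reagents that add atoms: tert-butyl hydroperoxide, CC(C)(C)OO
Why: Dirhodium caprolactamate-catalysed allylic oxidation with tert-butyl hydroperoxide, known to take cyclohexenes to enones and enones on to ene-diones. The tert-butylperoxy radical should first abstract the C4 hydrogen, whose radical is delocalised through C2=C3 into the coumarin, and then the γ-hydrogen at C1 of enone 15; the side-chain CH2 gives only a simple allyl radical and is shielded by the quaternary C5. No stereocentre is formed, and the descriptor returns to R through the priority rules.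

Step 11
Reactants: 16 3-[(4R)-4-hydroxy-3,6-dioxo-4-(prop-2-en-1-yl)cyclohex-1-en-1-yl]-7-methoxy-2H-chromen-2-one
Product: 17 3-[(4R)-4-hydroxy-4-(3-methylbut-2-en-1-yl)-3,6-dioxocyclohex-1-en-1-yl]-7-methoxy-2H-chromen-2-one
Conditions: 2-methyl-2-butene (excess), second-generation Grubbs catalyst (H2IMes)(PCy3)Cl2Ru=CHPh (5 mol %), CH2Cl2, 40 °C
Reagents that add atoms: 2-methyl-2-butene, CC=C(C)C
Why: Olefin cross-metathesis of a terminal allyl group with 2-methyl-2-butene is the standard allyl-to-prenyl conversion. It is neutral, so the dehydration-prone carbinol survives, and the conjugated trisubstituted C2=C3 and C3'=C4' bonds are inert to the ruthenium carbene.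

## Compound list

1 | 2-hydroxy-4-methoxybenzaldehyde | COc1ccc(C=O)c(O)c1 | starting material
2 | ethyl acetoacetate | CCOC(=O)CC(C)=O | starting material
3 | 3-acetyl-7-methoxy-2H-chromen-2-one | COc1ccc2cc(C(C)=O)c(=O)oc2c1 | intermediate
4 | 1-(7-methoxy-2-oxo-2H-chromen-3-yl)ethenyl trifluoromethanesulfonate | COc1ccc2cc(C(=C)OS(=O)(=O)C(F)(F)F)c(=O)oc2c1 | intermediate
5 | 3-(buta-1,3-dien-2-yl)-7-methoxy-2H-chromen-2-one | COc1ccc2cc(C(=C)C=C)c(=O)oc2c1 | intermediate
6 | 2,2-dimethyl-1,3-dioxan-5-one | CC1(C)OCC(=O)CO1 | starting material
7 | 2,2-dimethyl-4H-1,3-dioxin-5-yl benzoate | CC1(C)OCC(OC(=O)c2ccccc2)=CO1 | intermediate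
8 | 3-oxoprop-1-en-2-yl benzoate (α-(benzoyloxy)acrolein) | C=C(OC(=O)c1ccccc1)C=O | intermediate
9 | (1R)-1-formyl-4-(7-methoxy-2-oxo-2H-chromen-3-yl)cyclohex-3-en-1-yl benzoate | COc1ccc2cc(C3=CC[C@@](OC(=O)c4ccccc4)(C=O)CC3)c(=O)oc2c1 | intermediate
10 | (1R)-1-(hydroxymethyl)-4-(7-methoxy-2-oxo-2H-chromen-3-yl)cyclohex-3-en-1-yl benzoate | COc1ccc2cc(C3=CC[C@@](OC(=O)c4ccccc4)(CO)CC3)c(=O)oc2c1 | intermediate
11 | 3-[(4R)-4-hydroxy-4-(hydroxymethyl)cyclohex-1-en-1-yl]-7-methoxy-2H-chromen-2-one | COc1ccc2cc(C3=CC[C@@](O)(CO)CC3)c(=O)oc2c1 | intermediate
12 | [(1R)-1-hydroxy-4-(7-methoxy-2-oxo-2H-chromen-3-yl)cyclohex-3-en-1-yl]methyl 4-methylbenzenesulfonate | COc1ccc2cc(C3=CC[C@@](O)(COS(=O)(=O)c4ccc(C)cc4)CC3)c(=O)oc2c1 | intermediate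
13 | 7-methoxy-3-[(3R)-1-oxaspiro[2.5]oct-5-en-6-yl]-2H-chromen-2-one | COc1ccc2cc(C3=CC[C@@]4(CO4)CC3)c(=O)oc2c1 | intermediate
14 | 3-[(4S)-4-hydroxy-4-(prop-2-en-1-yl)cyclohex-1-en-1-yl]-7-methoxy-2H-chromen-2-one | COc1ccc2cc(C3=CC[C@@](O)(CC=C)CC3)c(=O)oc2c1 | intermediate
15 | 3-[(4S)-4-hydroxy-3-oxo-4-(prop-2-en-1-yl)cyclohex-1-en-1-yl]-7-methoxy-2H-chromen-2-one | COc1ccc2cc(C3=CC(=O)[C@@](O)(CC=C)CC3)c(=O)oc2c1 | intermediate
16 | 3-[(4R)-4-hydroxy-3,6-dioxo-4-(prop-2-en-1-yl)cyclohex-1-en-1-yl]-7-methoxy-2H-chromen-2-one | COc1ccc2cc(C3=CC(=O)[C@@](O)(CC=C)CC3=O)c(=O)oc2c1 | intermediate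
17 | 3-[(4R)-4-hydroxy-4-(3-methylbut-2-en-1-yl)-3,6-dioxocyclohex-1-en-1-yl]-7-methoxy-2H-chromen-2-one | COc1ccc2cc(C3=CC(=O)[C@@](O)(CC=C(C)C)CC3=O)c(=O)oc2c1 | target

## Step count and points of risk

Total: 11 steps. Longest linear sequence: 9 steps (steps 1, 2, 3, 6, 7, 8, 9, 10, 11), with a two-step branch (steps 4, 5) for the dienophile.

**Step 6 (key step).**
- What may go wrong: the diene carries an electron-poor alkenyl lactone at C2 and may react sluggishly with the iminium ion. Dimerisation of the diene or polymerisation of the acyloxyacrolein could then compete. Raising the temperature to compensate could erode the facial selectivity.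
- Fallback: from diene 5, a chiral Lewis acid replaces the iminium catalyst and 2-bromoacrolein replaces 8. The catalyst is the N-protonated B-(o-tolyl) oxazaborolidine of α,α-diphenylprolinol with Tf2NH, in the enantiomer that gives the (S)-bromide. The adduct would be (1S)-1-bromo-4-(7-methoxy-2-oxo-2H-chromen-3-yl)cyclohex-3-ene-1-carbaldehyde F1. NaBH4 would reduce it to the bromohydrin 3-[(4S)-4-bromo-4-(hydroxymethyl)cyclohex-1-en-1-yl]-7-methoxy-2H-chromen-2-one F2. K2CO3 in MeOH would close F2 with inversion at C5 and rejoin the route at epoxide 13. The same two ring bonds are formed.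

**Step 2.**
- What may go wrong: the O-triflylated ketone is a stabilised cation. Capture of that cation at C4' by triflate, or incomplete proton loss, could give decomposition in place of clean enol triflate formation.
- Fallback: from ketone 3, vinylcerium (CH2=CHMgBr, anhydrous CeCl3, THF, −78 °C) should add 1,2 to the acetyl group. The product is the tertiary allylic alcohol 3-(2-hydroxybut-3-en-2-yl)-7-methoxy-2H-chromen-2-one F3. Dehydration with Burgess reagent, which can only take a methyl hydrogen, would give diene 5 and make step 3 unnecessary.

**Step 9.**
- What may go wrong: the vinyl Grignard reagent may add to the lactone carbonyl or to C4' of the coumarin faster than the copper-mediated opening of the neopentyl-like epoxide terminus.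
- Fallback: from epoxide 13, a radical path avoids carbanions. LiI and AcOH in THF would open the epoxide at CH2 to the iodohydrin 3-[(4R)-4-hydroxy-4-(iodomethyl)cyclohex-1-en-1-yl]-7-methoxy-2H-chromen-2-one F4. Nickel-catalysed reductive cross-electrophile coupling with vinyl bromide (NiBr2(dme), 4,4'-di-tert-butyl-2,2'-bipyridine, Zn, DMA) would then give 14.

**Step 10.**
- What may go wrong: hydrogen abstraction from the side-chain CH2 may compete, above all in the slower second oxidation. The peroxyl radical may add to the newly formed ene-dione. The product may lose water towards the quinone if the medium turns acidic or basic.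
- Fallback: the oxidation is stopped at enone 15 (less oxidant, rt) and 15 is isolated. TESOTf and Et3N would give 3-[(4R)-4-(prop-2-en-1-yl)-4,5-bis(triethylsilyloxy)cyclohexa-1,5-dien-1-yl]-7-methoxy-2H-chromen-2-one F5; since C5 is quaternary, the dienol ether can only form towards C1. Singlet oxygen (O2, tetraphenylporphyrin, light, CH2Cl2, −78 °C) adds across C1 and C4 and ignores the terminal alkene. Treatment with Et3N would then give the ene-dione 3-[(4R)-3,6-dioxo-4-(prop-2-en-1-yl)-4-(triethylsilyloxy)cyclohex-1-en-1-yl]-7-methoxy-2H-chromen-2-one F6. HF·pyridine in THF at 0 °C would return the route to 16.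

## Further compounds

F1 | step 6 | (1S)-1-bromo-4-(7-methoxy-2-oxo-2H-chromen-3-yl)cyclohex-3-ene-1-carbaldehyde | COc1ccc2cc(C3=CC[C@](Br)(C=O)CC3)c(=O)oc2c1
F2 | step 6 | 3-[(4S)-4-bromo-4-(hydroxymethyl)cyclohex-1-en-1-yl]-7-methoxy-2H-chromen-2-one | COc1ccc2cc(C3=CC[C@](Br)(CO)CC3)c(=O)oc2c1
F3 | step 2 | 3-(2-hydroxybut-3-en-2-yl)-7-methoxy-2H-chromen-2-one (racemic) | COc1ccc2cc(C(C)(O)C=C)c(=O)oc2c1
F4 | step 9 | 3-[(4R)-4-hydroxy-4-(iodomethyl)cyclohex-1-en-1-yl]-7-methoxy-2H-chromen-2-one | COc1ccc2cc(C3=CC[C@@](O)(CI)CC3)c(=O)oc2c1
F5 | step 10 | 3-[(4R)-4-(prop-2-en-1-yl)-4,5-bis(triethylsilyloxy)cyclohexa-1,5-dien-1-yl]-7-methoxy-2H-chromen-2-one | COc1ccc2cc(C3=CC[C@](O[Si](CC)(CC)CC)(CC=C)C(O[Si](CC)(CC)CC)=C3)c(=O)oc2c1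
F6 | step 10 | 3-[(4R)-3,6-dioxo-4-(prop-2-en-1-yl)-4-(triethylsilyloxy)cyclohex-1-en-1-yl]-7-methoxy-2H-chromen-2-one | COc1ccc2cc(C3=CC(=O)[C@@](O[Si](CC)(CC)CC)(CC=C)CC3=O)c(=O)oc2c1
A1 | alternative 1 | 3-[(4R)-3,6-dioxo-4-(3-methylbut-2-en-1-yl)-4-(triethylsilyloxy)cyclohex-1-en-1-yl]-7-methoxy-2H-chromen-2-one | COc1ccc2cc(C3=CC(=O)[C@@](O[Si](CC)(CC)CC)(CC=C(C)C)CC3=O)c(=O)oc2c1
A2 | alternative 1 | S-phenyl (3R,5Z)-6-(7-methoxy-2-oxo-2H-chromen-3-yl)-3-(3-methylbut-2-en-1-yl)-4-oxo-6-(tributylstannyl)-3-(triethylsilyloxy)hex-5-enethioate | COc1ccc2cc(/C([Sn](CCCC)(CCCC)CCCC)=C/C(=O)[C@@](O[Si](CC)(CC)CC)(CC=C(C)C)CC(=O)Sc3ccccc3)c(=O)oc2c1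
A3 | alternative 2 | 3-{[(5R)-5-(hydroxymethyl)-5-(3-methylbut-2-en-1-yl)-4,5-dihydro-1,2-oxazol-3-yl]methyl}-7-methoxy-2H-chromen-2-one | OC[C@@]1(CC=C(C)C)CC(Cc2cc3ccc(OC)cc3oc2=O)=NO1
A4 | alternative 2 | N-hydroxy-2-(7-methoxy-2-oxo-2H-chromen-3-yl)ethanimidoyl chloride | COc1ccc2cc(CC(Cl)=NO)c(=O)oc2c1
A5 | alternative 2 | 5-methyl-2-methylidenehex-4-en-1-ol (2-prenylallyl alcohol) | C=C(CO)CC=C(C)C
A6 | alternative 3 | 3-[(4R)-4-hydroxy-6,6-dimethoxy-4-(3-methylbut-2-en-1-yl)-3-oxocyclohex-1-en-1-yl]-7-methoxy-2H-chromen-2-one | COc1ccc2cc(C3=CC(=O)[C@@](O)(CC=C(C)C)CC3(OC)OC)c(=O)oc2c1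
A7 | alternative 3 | 2-[(4R)-4-hydroxy-6,6-dimethoxy-4-(3-methylbut-2-en-1-yl)-3-oxocyclohex-1-en-1-yl]acetic acid | OC(=O)CC1=CC(=O)[C@@](O)(CC=C(C)C)CC1(OC)OC
A8 | alternative 3 | 2-formyl-5-methoxyphenyl 2-[(4R)-4-hydroxy-6,6-dimethoxy-4-(3-methylbut-2-en-1-yl)-3-oxocyclohex-1-en-1-yl]acetate | COc1ccc(C=O)c(OC(=O)CC2=CC(=O)[C@@](O)(CC=C(C)C)CC2(OC)OC)c1
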